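**Assumption:** the target SMILES has no stereodescriptors and no stereocentres, and neither biaryl axis is configurationally stable at room temperature (the 2,2' axis has only OH/H ortho groups; the 4,4'' axis is of the unsubstituted 1,1'-binaphthyl type, barrier about 23–24 kcal/mol). The target is therefore made as the single constitutional isomer and no stereocontrol is needed.

## Retrosynthetic overview

1. Target 10 (ring A = terminal 2-linked unit, ring B = central unit, ring C = terminal 4-linked unit) comes from 9 by one fluoride step that removes the TIPS group and the silicon tether.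
2. 9 comes from a Suzuki–Miyaura coupling at the para–para bond (C4 of ring B to C4 of ring C): tethered bromide 8 plus boronate 5.
3. 8 comes from the new step: a silicon-tethered anodic dehydrogenative ortho–ortho coupling of mixed bis(naphthyloxy)silane 7. It forms the 2,2' bond and the only new ring, a temporary seven-membered dioxasilepine.
4. 7 and 5 come from 8-methoxynaphthalen-1-ol 2 and its para-bromide 3. All three naphthalene bicycles come intact from naphthalene-1,8-diol 1; no carbocycle is built.

## Route

**Step 1**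
Reactants: 1 naphthalene-1,8-diol
Product: 2 8-methoxynaphthalen-1-ol
Conditions: MeI (1.05 equiv), K2CO3 (1.0 equiv), acetone, reflux
Reagents that add atoms: iodomethane, CI
Why: Williamson ether synthesis; the mono-naphthoxide is stabilised by the peri O–H···O hydrogen bond and the remaining OH of the product, hydrogen-bonded to OMe, is much less acidic, so alkylation stops at the mono-ether.

**Step 2**
Reactants: 2 8-methoxynaphthalen-1-ol
Product: 3 4-bromo-8-methoxynaphthalen-1-ol
Conditions: NBS (1.0 equiv), MeCN, −20 → 0 °C, dark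
Reagents that add atoms: N-bromosuccinimide, BrN1C(=O)CCC1=O
Why: Electrophilic aromatic bromination; the free OH makes its own ring the more nucleophilic one and NBS in a polar solvent attacks the para (alpha) carbon C4, while one equivalent at low temperature limits 2-bromo and 2,4-dibromo by-products.

**Step 3**
Reactants: 3 4-bromo-8-methoxynaphthalen-1-ol
Product: 4 [(4-bromo-8-methoxynaphthalen-1-yl)oxy]tri(propan-2-yl)silane
Conditions: TIPSOTf (1.2 equiv), 2,6-lutidine (2 equiv), CH2Cl2, 0 °C → rt
Reagents that add atoms: tri(propan-2-yl)silyl trifluoromethanesulfonate, CC(C)[Si](OS(=O)(=O)C(F)(F)F)(C(C)C)C(C)C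
Why: O-silylation of the hindered, hydrogen-bonded naphthol with a silyl triflate; the TIPS ether is stable to the later basic palladium steps and is removed by fluoride together with the tether.

**Step 4**
Reactants: 4 [(4-bromo-8-methoxynaphthalen-1-yl)oxy]tri(propan-2-yl)silane
Product: 5 {[8-methoxy-4-(4,4,5,5-tetramethyl-1,3,2-dioxaborolan-2-yl)naphthalen-1-yl]oxy}tri(propan-2-yl)silane
Conditions: B2pin2 (1.3 equiv), PdCl2(dppf) (5 mol %), KOAc (3 equiv), 1,4-dioxane, 90 °C
Reagents that add atoms: bis(pinacolato)diboron, CC1(C)OB(OC1(C)C)B1OC(C)(C)C(C)(C)O1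
Why: Miyaura borylation of the aryl bromide; KOAc is too weak a base to touch the aryl silyl ether or to promote biaryl homocoupling.

**Step 5**
Reactants: 2 8-methoxynaphthalen-1-ol; 3 4-bromo-8-methoxynaphthalen-1-ol
Product: 7 di-tert-butyl[(4-bromo-8-methoxynaphthalen-1-yl)oxy][(8-methoxynaphthalen-1-yl)oxy]silane, via silyl triflate 6 (not isolated)
Conditions: 2, tBu2Si(OTf)2 (1.0 equiv), 2,6-lutidine (3 equiv), CH2Cl2, −78 → 0 °C, 30 min; then 3 (1.05 equiv), DMAP (0.2 equiv), 0 → 35 °C
Reagents that add atoms: di-tert-butylsilyl bis(trifluoromethanesulfonate), CC(C)(C)[Si](OS(=O)(=O)C(F)(F)F)(OS(=O)(=O)C(F)(F)F)C(C)(C)C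
Why: Sequential nucleophilic substitution at silicon; the first triflate is displaced fast at −78 °C and the second much more slowly on the now crowded silicon, so mono-aryloxy silyl triflate 6 accumulates and is then captured by the second naphthol under DMAP catalysis (kept cold and brief so the peri OMe does not attack the silyl triflate).

**Step 6**
Reactants: 7 di-tert-butyl[(4-bromo-8-methoxynaphthalen-1-yl)oxy][(8-methoxynaphthalen-1-yl)oxy]silane
Product: 8 cyclic di-tert-butylsilylene ether of 4-bromo-8,8'-dimethoxy-[2,2'-binaphthalene]-1,1'-diol (a dinaphtho-fused seven-membered 1,3,2-dioxasilepine; O1 and O1' bridged by Si(tBu)2, new C2–C2' bond)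
Conditions: constant current (2 mA cm−2, 2.2 F mol−1), undivided cell, boron-doped diamond anode, platinum cathode, MeBu3N(O3SOMe) (0.1 M), HFIP/CH2Cl2 (4:1), 5 mM in 7, 20 °C
Reagents that add atoms: none
Why: Proposed new method: silicon-tethered intramolecular anodic dehydrogenative ortho–ortho coupling. The bromine-free, more electron-rich naphthyl silyl ether (ring A) is oxidised first to its radical cation, which HFIP stabilises. The O–Si–O tether (O···O about 2.6 Å) stacks the two naphthalenes so that C2 of ring A and C2 of ring B are the only carbon pair within bonding distance; the para carbons cannot reach each other and the para position of ring B is blocked by Br. C–C bond formation gives a seven-membered cyclohexadienyl-type radical cation, and a second electron transfer with loss of two protons rearomatises both rings while the cathode releases H2. Intermolecular para coupling of ring A is suppressed by high dilution and the bulky tBu2Si group, and the charge is limited to about 2.2 F mol−1 to avoid over-oxidation of 8. The closest known reaction types are the intermolecular anodic phenol–arene dehydrogenative cross-coupling in HFIP, the palladium-catalysed silicon-tethered C–H arylation of bis(aryloxy)silanes bearing an ortho bromide, and the trivalent-iodine oxidative coupling of silaketal-tethered aryl ethers; a dehydrogenative C–H/C–H coupling across an Ar–O–Si–O–Ar tether has not been shown.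

**Step 7**
Reactants: 8 cyclic di-tert-butylsilylene ether of 4-bromo-8,8'-dimethoxy-[2,2'-binaphthalene]-1,1'-diol; 5 {[8-methoxy-4-(4,4,5,5-tetramethyl-1,3,2-dioxaborolan-2-yl)naphthalen-1-yl]oxy}tri(propan-2-yl)silane
Product: 9 cyclic di-tert-butylsilylene ether of 8,8'-dimethoxy-4-{5-methoxy-4-[tri(propan-2-yl)silyloxy]naphthalen-1-yl}-[2,2'-binaphthalene]-1,1'-diol
Conditions: 5 (1.3 equiv), Pd(OAc)2 (5 mol %), SPhos (10 mol %), K3PO4 (3 equiv), toluene/H2O (20:1), 80 °C, degassed
Reagents that add atoms: none
Why: Suzuki–Miyaura coupling of two alpha-naphthyl partners, each flanked only by one ortho hydrogen and one peri hydrogen, with a bulky biaryl phosphine; the hindered tBu2Si tether and the TIPS ether tolerate the weak phosphate base, and the new axis is not configurationally stable so no stereochemical issue arises.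

**Step 8**
Reactants: 9 cyclic di-tert-butylsilylene ether of 8,8'-dimethoxy-4-{5-methoxy-4-[tri(propan-2-yl)silyloxy]naphthalen-1-yl}-[2,2'-binaphthalene]-1,1'-diol
Product: 10 4-(4-hydroxy-5-methoxynaphthalen-1-yl)-8,8'-dimethoxy-[2,2'-binaphthalene]-1,1'-diol (target)
Conditions: Bu4NF (3.5 equiv), AcOH (3.5 equiv), THF, 0 °C → rt, argon
Reagents that add atoms: none
Why: Fluoride-driven cleavage of all three aryl O–Si bonds (desilylation, driven by the strong Si–F bond); the acetic acid buffer protonates each naphthoxide at once, so the electron-rich tri-naphthol is not air-oxidised, and there is no stereocentre to set or scramble.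

## Compound list

1 | naphthalene-1,8-diol | Oc1cccc2cccc(O)c12 | starting material
2 | 8-methoxynaphthalen-1-ol | COc1cccc2cccc(O)c12 | intermediate
3 | 4-bromo-8-methoxynaphthalen-1-ol | COc1cccc2c(Br)ccc(O)c12 | intermediate
4 | [(4-bromo-8-methoxynaphthalen-1-yl)oxy]tri(propan-2-yl)silane | COc1cccc2c(Br)ccc(O[Si](C(C)C)(C(C)C)C(C)C)c12 | intermediate
5 | {[8-methoxy-4-(4,4,5,5-tetramethyl-1,3,2-dioxaborolan-2-yl)naphthalen-1-yl]oxy}tri(propan-2-yl)silane | COc1cccc2c(B3OC(C)(C)C(C)(C)O3)ccc(O[Si](C(C)C)(C(C)C)C(C)C)c12 | intermediate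
6 | di-tert-butyl[(8-methoxynaphthalen-1-yl)oxy]silyl trifluoromethanesulfonate (not isolated) | COc1cccc2cccc(O[Si](OS(=O)(=O)C(F)(F)F)(C(C)(C)C)C(C)(C)C)c12 | intermediate
7 | di-tert-butyl[(4-bromo-8-methoxynaphthalen-1-yl)oxy][(8-methoxynaphthalen-1-yl)oxy]silane | COc1cccc2cccc(O[Si](Oc3ccc(Br)c4cccc(OC)c34)(C(C)(C)C)C(C)(C)C)c12 | intermediate
8 | cyclic di-tert-butylsilylene ether of 4-bromo-8,8'-dimethoxy-[2,2'-binaphthalene]-1,1'-diol | COc1cccc2ccc3-c4cc(Br)c5cccc(OC)c5c4O[Si](C(C)(C)C)(C(C)(C)C)Oc3c12 | intermediate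
9 | cyclic di-tert-butylsilylene ether of 8,8'-dimethoxy-4-{5-methoxy-4-[tri(propan-2-yl)silyloxy]naphthalen-1-yl}-[2,2'-binaphthalene]-1,1'-diol | COc1cccc2ccc3-c4cc(-c6ccc(O[Si](C(C)C)(C(C)C)C(C)C)c7c(OC)cccc67)c5cccc(OC)c5c4O[Si](C(C)(C)C)(C(C)(C)C)Oc3c12 | intermediate
10 | 4-(4-hydroxy-5-methoxynaphthalen-1-yl)-8,8'-dimethoxy-[2,2'-binaphthalene]-1,1'-diol | COc1cccc2ccc(-c3cc(-c4ccc(O)c5c(OC)cccc45)c4cccc(OC)c4c3O)c(O)c12 | target

## Summary

Total step count: 8.
Longest linear sequence: 6 steps (1, 2, 5, 6, 7, 8; the branch 1, 2, 3, 4, 7, 8 is equally long).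

## Three steps most likely to fail

**Step 6 (proposed new step).** Likely failure modes are intermolecular coupling through the free para position of ring A and over-oxidation of 8. The fallback uses known chemistry: the para–para bond is made first and the 2,2' bond is closed by the established palladium-catalysed silicon-tethered C–H arylation of an ortho-bromoaryl silane. It sets out from 2, 3 and 5 and comes back to the route at 9. Compound 2 is brominated ortho to the hydroxyl (NBS, 10 mol % iPr2NH, CH2Cl2, 0 °C) to give 2-bromo-8-methoxynaphthalen-1-ol F1. Free naphthol 3 is coupled with boronate 5 (Pd(OAc)2, SPhos, K3PO4, degassed dioxane/H2O, 80 °C) to give 8-methoxy-4-{5-methoxy-4-[tri(propan-2-yl)silyloxy]naphthalen-1-yl}naphthalen-1-ol F2. F1 is treated with tBu2Si(OTf)2 and 2,6-lutidine (CH2Cl2, −78 → 0 °C) to give [(2-bromo-8-methoxynaphthalen-1-yl)oxy]di-tert-butylsilyl trifluoromethanesulfonate F3, which is not isolated and is quenched with F2 and DMAP to give [(2-bromo-8-methoxynaphthalen-1-yl)oxy]di-tert-butyl[(8-methoxy-4-{5-methoxy-4-[tri(propan-2-yl)silyloxy]naphthalen-1-yl}naphthalen-1-yl)oxy]silane F4. Heating F4 with Pd(OAc)2, PCy3·HBF4, K2CO3 and PivOH in DMA at 110 °C lets zerovalent palladium insert into the C2–Br bond of ring A; the only C–H bond within reach is C2–H of ring B, so the dioxasilepine closes and 9 is obtained.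

**Step 5 (mixed silane).** Likely failure modes are symmetrical silanes from scrambling and loss of the peri methoxy group at the silyl triflate stage. The fallback makes the tether symmetrical and differentiates the two halves afterwards; it sets out from 3 and comes back to the route at 9. Two equivalents of 3 react with tBu2Si(OTf)2 (2,6-lutidine, DMAP, CH2Cl2, 0 → 35 °C) through [(4-bromo-8-methoxynaphthalen-1-yl)oxy]di-tert-butylsilyl trifluoromethanesulfonate F5, not isolated, to give bis[(4-bromo-8-methoxynaphthalen-1-yl)oxy]di-tert-butylsilane F6. The anodic closure under the conditions of step 6, now with both para positions blocked by bromine, gives the cyclic di-tert-butylsilylene ether of 4,4'-dibromo-8,8'-dimethoxy-[2,2'-binaphthalene]-1,1'-diol F7. One of its two equivalent bromides is coupled with 5 (0.8 equiv, conditions of step 7; statistical, unreacted F7 recycled) to give the cyclic di-tert-butylsilylene ether of 4-bromo-8,8'-dimethoxy-4'-{5-methoxy-4-[tri(propan-2-yl)silyloxy]naphthalen-1-yl}-[2,2'-binaphthalene]-1,1'-diol F8. Hydrogenolysis of the remaining C–Br bond (H2, 1 atm, Pd/C, NaOAc, EtOAc/MeOH, rt) gives 9.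

**Step 7 (Suzuki–Miyaura coupling).** Likely failure modes are protodeboronation of the electron-rich boronate 5 and opening of the dioxasilepine by aqueous base. The fallback is an anhydrous, base-free Negishi coupling with the polarity taken from the bromide; it sets out from 4 (bypassing 5), uses bromide 8, and comes back to the route at 9. Bromide 4 undergoes bromine–lithium exchange (n-BuLi, THF, −78 °C) to {5-methoxy-4-[tri(propan-2-yl)silyloxy]naphthalen-1-yl}lithium F9. Transmetalation with ZnCl2 gives chlorido{5-methoxy-4-[tri(propan-2-yl)silyloxy]naphthalen-1-yl}zinc F10. Coupling of F10 with 8 (Pd2(dba)3, SPhos, THF, 60 °C) gives 9.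

## Further compounds

F1 | step 6 | 2-bromo-8-methoxynaphthalen-1-ol | COc1cccc2ccc(Br)c(O)c12
F2 | step 6 | 8-methoxy-4-{5-methoxy-4-[tri(propan-2-yl)silyloxy]naphthalen-1-yl}naphthalen-1-ol | COc1cccc2c(-c3ccc(O[Si](C(C)C)(C(C)C)C(C)C)c4c(OC)cccc34)ccc(O)c12
F3 | step 6 | [(2-bromo-8-methoxynaphthalen-1-yl)oxy]di-tert-butylsilyl trifluoromethanesulfonate | COc1cccc2ccc(Br)c(O[Si](OS(=O)(=O)C(F)(F)F)(C(C)(C)C)C(C)(C)C)c12
F4 | step 6 | [(2-bromo-8-methoxynaphthalen-1-yl)oxy]di-tert-butyl[(8-methoxy-4-{5-methoxy-4-[tri(propan-2-yl)silyloxy]naphthalen-1-yl}naphthalen-1-yl)oxy]silane | COc1cccc2ccc(Br)c(O[Si](Oc3ccc(-c4ccc(O[Si](C(C)C)(C(C)C)C(C)C)c5c(OC)cccc45)c4cccc(OC)c34)(C(C)(C)C)C(C)(C)C)c12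
F5 | step 5 | [(4-bromo-8-methoxynaphthalen-1-yl)oxy]di-tert-butylsilyl trifluoromethanesulfonate | COc1cccc2c(Br)ccc(O[Si](OS(=O)(=O)C(F)(F)F)(C(C)(C)C)C(C)(C)C)c12
F6 | step 5 | bis[(4-bromo-8-methoxynaphthalen-1-yl)oxy]di-tert-butylsilane | COc1cccc2c(Br)ccc(O[Si](Oc3ccc(Br)c4cccc(OC)c34)(C(C)(C)C)C(C)(C)C)c12
F7 | step 5 | cyclic di-tert-butylsilylene ether of 4,4'-dibromo-8,8'-dimethoxy-[2,2'-binaphthalene]-1,1'-diol | COc1cccc2c(Br)cc3-c4cc(Br)c5cccc(OC)c5c4O[Si](C(C)(C)C)(C(C)(C)C)Oc3c12
F8 | step 5 | cyclic di-tert-butylsilylene ether of 4-bromo-8,8'-dimethoxy-4'-{5-methoxy-4-[tri(propan-2-yl)silyloxy]naphthalen-1-yl}-[2,2'-binaphthalene]-1,1'-diol | COc1cccc2c(Br)cc3-c4cc(-c6ccc(O[Si](C(C)C)(C(C)C)C(C)C)c7c(OC)cccc67)c5cccc(OC)c5c4O[Si](C(C)(C)C)(C(C)(C)C)Oc3c12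
F9 | step 7 | {5-methoxy-4-[tri(propan-2-yl)silyloxy]naphthalen-1-yl}lithium | [Li]c1ccc(O[Si](C(C)C)(C(C)C)C(C)C)c2c(OC)cccc12
F10 | step 7 | chlorido{5-methoxy-4-[tri(propan-2-yl)silyloxy]naphthalen-1-yl}zinc | Cl[Zn]c1ccc(O[Si](C(C)C)(C(C)C)C(C)C)c2c(OC)cccc12
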